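The readings are simulated for an exercise; the scatter is artificial.

Reckon the product excess from one ratio. Assume each substrate is consumed pseudo-first-order in itself, with catalyst and reagent entering both rates alike. Let f and g be the parts of its own charge left of the left-handed and right-handed substrate. Then ln f = s·ln g, where s is the selectivity factor. The excess e is g − f divided by the sum of the two parts reacted, and the part reacted c is the mean of those two parts.

| setting | Monday's | Tuesday's | flask |
|---|---|---|---|
| left-handed substrate | 0.0050 M | 0.0034 M | 0.0050 M |
| right-handed substrate | 0.0050 M | 0.0034 M | 0.0050 M |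
| reagent | 5.5 mM | 5.5 mM | 5.50 mM |
| free catalyst | 29 µM | 29 µM | 29 µM |
| impurity | 13 µM | 13 µM | 13 µM |
| remark | the very flask that is asked about, followed so far | run made earlier |  |
| time |  |  | 4.0 min |

- Monday's (time / s: left-handed product / %, right-handed product / %, left-handed substrate / %): 10.0: 8, 0, 40; 15.0: 14, 2, 37; 25.0: 18, 1, 31; 40.0: 23, 2, 26; 50.0: 28, 5, 24
- Tuesday's (time / min: left-handed product / %, right-handed product / %, left-handed substrate / %): 0.250: 16, 0, 35; 0.833: 30, 7, 17; 1.33: 38, 9, 15; 2.00: 40, 9, 9; 3.00: 40, 13, 6; 4.00: 43, 14, 5

(standard deviation of a reading: 1.5 percentage points)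

- free catalyst is single-handed; left-handed substrate and right-handed substrate are mirror images of each other, charged as a racemate, each of them at the stated concentration
- what may be going on: free catalyst + left-handed substrate <-> catalyst intermediate A; free catalyst + right-handed substrate <-> catalyst intermediate B; reagent + catalyst intermediate A -> free catalyst + left-handed product; reagent + catalyst intermediate B -> free catalyst + right-handed product; free catalyst <-> dormant form; free catalyst -> spent catalyst A; free catalyst + impurity -> spent catalyst B
- an excess is the difference of the two amounts in percent of their sum
- an excess is below zero if the other one leads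

* excess of left-handed product over right-handed product in the product at 25 s
* excess of left-handed product over right-handed product in the product at 4.0 min
* part of the left-handed substrate and right-handed substrate charged together that has reacted at 4.0 min

Start with Tuesday's last row, remembering that each substrate is half of the percent basis. Left-handed substrate at 5 % and right-handed product at 14 % give s = 7.01.

For the early time, take Monday's 31 % at 25.0 s, so f = 62.0 % and e = 70.4 %.

For the late time, reckon the reagent, one per product. At 50.0 s Monday's readings leave 2.20 mM of reagent. Let it fall straight to a third of that by 4.0 min, a mean of 1.47 mM.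

Tuesday's left-handed substrate falls between 2.00 min and 4.00 min with a rate constant of 0.294 min⁻¹, at the 1.90 mM of reagent that the readings at 3.00 min leave. Scale that constant by reagent, and f at 4.0 min comes to 23.4 %.

The weak link is s, which hangs on two readings, each good to 1.5 percentage points. Reforge it by summing over the rows of both runs: −ln f totals 11.2, and −ln g totals 1.38. The selectivity factor, the ratio of the two sums, is s = 8.07.

Commit to an excess of 73.7 % at 25 s, then an excess of 64.6 % with 46.5 % reacted at 4.0 min.

The forecast gives 71 %, 61 % and 49 %, on the grounds “Selectivity from the left-handed and right-handed conversions gives kL/kR ≈ 7–8.”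

The flask gives 76.9 %, 66.9 % and 47.9 %.

    free catalyst + left-handed substrate ⇌ catalyst intermediate A (K = 380 M⁻¹, k = 70000 M⁻¹ s⁻¹)
    free catalyst + right-handed substrate ⇌ catalyst intermediate B (K = 120 M⁻¹, k = 8800 M⁻¹ s⁻¹)
    reagent + catalyst intermediate A → free catalyst + left-handed product (k = 2300 M⁻¹ s⁻¹)
    reagent + catalyst intermediate B → free catalyst + right-handed product (k = 780 M⁻¹ s⁻¹)
    free catalyst ⇌ dormant form (K = 0.440, k = 0.0430 s⁻¹)
    free catalyst → spent catalyst A (k = 0.00910 s⁻¹)
    free catalyst + impurity → spent catalyst B (k = 1.20 × 10⁵ M⁻¹ s⁻¹)

Put the 20 % of its left-handed substrate that the flask keeps at 4.00 min into s: g comes to 81.9 %, and the flask keeps 84 % of its right-handed substrate. Now take the neighbour charged with 7.3 × 10⁻⁵ M of free catalyst, other charges held. It keeps 11 % of its left-handed substrate, so s gives g = 76.1 % and e = 57.6 %. That neighbour holds 79 % of its right-handed substrate and ends at an excess of 61.9 %.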